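**Plan**
1. Retrosynthesis first cuts the ArCH2–C bond at the ring carbon between the two enol carbons of the triketone ring (Mannich base / ortho-quinone methide coupling of two monomers). It then cuts, inside the triketone ring, the bond from the quaternary carbon to the ring carbonyl carbon that neighbours the butanoyl-bearing carbon.
2. Enabling feature: the quaternary carbon is the 2-position of a 1,3-dicarbonyl inside a cyclohexane-1,3,5-trione. The carbocycle is therefore the C-acyl isomer of a 6-(sec-alkyl)-4-hydroxy-2-pyranone in which the same carbonyl carbon acylates the enol oxygen of the other flanking carbonyl. The butanoyl carbon, its ring carbon and the adjacent C–O are carried as a fused isoxazole (temporary ring).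
3. Forward: 4-hydroxy-6-methyl-2-pyranone, two side-chain alkylations, 3-butanoylation and isoxazole annulation give the flat bicycle 7. A chiral-carbene-catalysed O-to-C acyl transfer turns the aromatic pyranone ring of 7 into the dearomatised carbocycle (the ring closure). N–O cleavage and hydrolysis then unmask triketone 11.
4. The aromatic monomer (phloroglucinol, butanoylation, 4-O-methylation, Mannich base 15) is joined last through the methylene carbon.
5. Stereochemistry: the only stereocenter, the quaternary carbon, is set in the ring closure by the chiral carbene catalyst. The process is enantioconvergent from racemic 7, whose side-chain stereocenter is erased on enolisation, and a quaternary center cannot epimerise afterwards.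

Key step: step 5

Remark: the triketone ring of 11, 17 and related compounds is written in the enol form of the given SMILES and the CIP descriptors refer to these drawings; compounds 3 to 7 are racemic at the side-chain carbon on purpose.

Step 1
Reactants: 1 4-hydroxy-6-methyl-2H-pyran-2-one
Product: 2 6-ethyl-4-hydroxy-2H-pyran-2-one
Conditions: LiN(iPr)2 (2.2 equiv), THF, −78 °C; MeI (1.05 equiv), −78 to −30 °C; then 1 M HCl
Reagents that add atoms: iodomethane, CI
Why: Deprotonation of the hydroxyl and then of the vinylogous 6-methyl group gives a dianion whose carbanion terminus is the most nucleophilic site, so C-methylation of the side chain should result (dianion alkylation of 4-hydroxy-2-pyranones); no stereocenter is formed.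

Step 2
Reactants: 2 6-ethyl-4-hydroxy-2H-pyran-2-one
Product: 3 4-hydroxy-6-(5-methylhex-4-en-2-yl)-2H-pyran-2-one (racemic)
Conditions: LiN(iPr)2 (2.2 equiv), THF, −78 °C; prenyl bromide (1.05 equiv), −78 to −20 °C; then 1 M HCl
Reagents that add atoms: 1-bromo-3-methylbut-2-ene (prenyl bromide), CC(C)=CCBr
Why: A second dianion alkylation at the same side-chain carbon, by SN2 attack on the reactive allylic bromide, should build the sec-alkyl group; the new stereocenter is racemic on purpose because step 5 erases it.

Step 3
Reactants: 3 4-hydroxy-6-(5-methylhex-4-en-2-yl)-2H-pyran-2-one (racemic)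
Product: 5 3-butanoyl-4-hydroxy-6-(5-methylhex-4-en-2-yl)-2H-pyran-2-one (racemic), via pyranyl butanoate 4 (not isolated)
Conditions: butanoic acid (1.1 equiv), DCC (1.1 equiv), DMAP (0.3 equiv), toluene, 23 °C then 90 °C
Reagents that add atoms: butanoic acid, CCCC(O)=O
Why: Steglich esterification of the 4-hydroxyl followed by DMAP-mediated O-to-C acyl migration (Fries-type) should place the butanoyl group on C3, the established access to 3-acyl-4-hydroxy-2-pyranones.

Step 4
Reactants: 5 3-butanoyl-4-hydroxy-6-(5-methylhex-4-en-2-yl)-2H-pyran-2-one (racemic)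
Product: 7 6-(5-methylhex-4-en-2-yl)-3-propyl-4H-pyrano[3,4-d][1,2]oxazol-4-one (racemic), via oxime 6 (not isolated)
Conditions: NH2OH (50% aq., 1.3 equiv), EtOH, 60 °C; then AcOH, 100 °C
Reagents that add atoms: hydroxylamine, NO
Why: Oxime formation at the most electrophilic (acyl) carbonyl and cyclodehydration of the oxime oxygen onto the vinylogous-acid carbon C4 should give the fused isoxazole (standard isoxazole synthesis from 2-acyl-1,3-dicarbonyl compounds), which masks the acidic 3-acyl-4-hydroxy unit.

Step 5
Reactants: 7 6-(5-methylhex-4-en-2-yl)-3-propyl-4H-pyrano[3,4-d][1,2]oxazol-4-one (racemic)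
Product: 9 (5R)-5-methyl-5-(3-methylbut-2-en-1-yl)-3-propyl-1,2-benzoxazole-4,6(5H,7H)-dione, via acyl azolium enolate 8 (not isolated)
Conditions: 5-benzyl-2-mesityl-6,7-dihydro-5H-pyrrolo[2,1-c][1,2,4]triazol-2-ium tetrafluoroborate (15 mol%, whichever enantiomer leads to (5R)-9), 2-tert-butyl-1,1,3,3-tetramethylguanidine (1.2 equiv), 4 Å molecular sieves, toluene, 40 °C; then aq. citric acid
Reagents that add atoms: none
Why: Proposed new method: the free carbene should add to the lactone carbonyl of 7 and open the enol ester to acyl azolium enolate 8; guanidine-mediated proton shifts convert the conjugated enolate into the minor enolate at the side-chain carbon, which attacks the azolium-activated carbonyl in a 6-(enolendo)-exo-trig closure that forms the bond between the former lactone carbonyl carbon and the side-chain carbon, and loss of the carbene gives 9. The closest known reaction types are the carbene-catalysed ionisation and recombination of enol esters, the Steglich rearrangement (O-to-C acyl transfer that creates quaternary carbons under chiral nucleophilic catalysis) and the achiral alkoxide-mediated rearrangement of enol lactones to cyclic 1,3-diones. The quaternary stereocenter is set in the C–C bond formation: the benzyl-bearing stereocenter of the catalyst leaves one face of the acyl azolium open, peri strain with the isoxazole 3-propyl group forces the azolium into the pseudo-axial position of the forming ring, and the enolate geometry that puts methyl rather than the prenyl methylene gauche to the azolium should react faster, the two geometries interconverting by proton transfer faster than they cyclise. Both enantiomers of 7 converge because the side-chain stereocenter is erased on enolisation. The step needs C- over O-acylation and ring-size control: O-acylation only regenerates 7 and is reversible under the catalyst, attack from the ring-side methylene would give a four-membered ring, the isoxazole removes the acidic hydroxyl and the aldol-prone butanoyl ketone, and the C-acylated product is withdrawn as its guanidinium enolate. The catalyst enantiomer is chosen to deliver (5R)-9.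

Step 6
Reactants: 9 (5R)-5-methyl-5-(3-methylbut-2-en-1-yl)-3-propyl-1,2-benzoxazole-4,6(5H,7H)-dione
Product: 10 (4R)-2-(1-aminobutylidene)-4-methyl-4-(3-methylbut-2-en-1-yl)cyclohexane-1,3,5-trione
Conditions: Mo(CO)6 (1.0 equiv), MeCN–H2O (15:1), 80 °C
Reagents that add atoms: none
Why: Molybdenum hexacarbonyl and water should cleave the weak N–O bond reductively to the vinylogous amide (known isoxazole-to-enaminone reduction) without touching the trisubstituted alkene or the quaternary stereocenter.

Step 7
Reactants: 10 (4R)-2-(1-aminobutylidene)-4-methyl-4-(3-methylbut-2-en-1-yl)cyclohexane-1,3,5-trione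
Product: 11 (4R)-2-butanoyl-3,5-dihydroxy-4-methyl-4-(3-methylbut-2-en-1-yl)cyclohexa-2,5-dien-1-one
Conditions: 2 M NaOH (3 equiv), MeOH, 60 °C; then 1 M HCl to pH 3, 0 °C
Reagents that add atoms: water (as aqueous NaOH), O
Why: Hydrolysis of the vinylogous primary amide by addition–elimination of hydroxide should give the triketone as its delocalised enolate, which shields the ring carbonyls from retro-Claisen opening, so the stereocenter is untouched.

Step 8
Reactants: 12 benzene-1,3,5-triol (phloroglucinol)
Product: 13 1-(2,4,6-trihydroxyphenyl)butan-1-one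
Conditions: butanoyl chloride (1.0 equiv), AlCl3 (3.5 equiv), PhNO2, 0 to 60 °C; then ice, 1 M HCl
Reagents that add atoms: butanoyl chloride, CCCC(Cl)=O
Why: Friedel–Crafts acylation of the symmetric electron-rich triol should stop at the monoketone, which is deactivated towards a second acylation.

Step 9
Reactants: 13 1-(2,4,6-trihydroxyphenyl)butan-1-one
Product: 14 1-(2,6-dihydroxy-4-methoxyphenyl)butan-1-one
Conditions: Me2SO4 (1.0 equiv), K2CO3 (1.0 equiv), acetone, 56 °C
Reagents that add atoms: dimethyl sulfate, COS(=O)(=O)OC
Why: The para hydroxyl is the only one not hydrogen-bonded to the ketone and forms the most nucleophilic phenoxide, so one equivalent of dimethyl sulfate should give the 4-methyl ether (Williamson-type O-methylation).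

Step 10
Reactants: 14 1-(2,6-dihydroxy-4-methoxyphenyl)butan-1-one
Product: 15 1-{3-[(dimethylamino)methyl]-2,6-dihydroxy-4-methoxyphenyl}butan-1-one
Conditions: Me2NH (40% aq., 1.0 equiv), HCHO (37% aq., 1.0 equiv), EtOH, 0 to 23 °C
Reagents that add atoms: formaldehyde, C=O; dimethylamine, CNC
Why: Phenolic Mannich reaction at one of the two equivalent free ring positions, with one equivalent of iminium to limit double aminomethylation.

Step 11
Reactants: 11 (4R)-2-butanoyl-3,5-dihydroxy-4-methyl-4-(3-methylbut-2-en-1-yl)cyclohexa-2,5-dien-1-one; 15 1-{3-[(dimethylamino)methyl]-2,6-dihydroxy-4-methoxyphenyl}butan-1-one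
Product: 17 (4R)-2-butanoyl-6-[(3-butanoyl-2,4-dihydroxy-6-methoxyphenyl)methyl]-3,5-dihydroxy-4-methyl-4-(3-methylbut-2-en-1-yl)cyclohexa-2,5-dien-1-one (elaphopilosin A), via ortho-quinone methide 16 (not isolated)
Conditions: 15 (1.1 equiv), toluene, 90 °C; then aq. citric acid
Reagents that add atoms: none
Why: Thermal loss of dimethylamine from the phenolic Mannich base, helped by protonation by the acidic triketone, should give ortho-quinone methide 16, which is trapped by Michael addition of the enolate of 11 through its only ring CH carbon; no stereocenter is formed and the quaternary center is not affected.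

**Compound list**
1 | 4-hydroxy-6-methyl-2H-pyran-2-one | CC1=CC(O)=CC(=O)O1 | starting material
2 | 6-ethyl-4-hydroxy-2H-pyran-2-one | CCC1=CC(O)=CC(=O)O1 | intermediate
3 | 4-hydroxy-6-(5-methylhex-4-en-2-yl)-2H-pyran-2-one (racemic) | CC(CC=C(C)C)C1=CC(O)=CC(=O)O1 | intermediate
4 | 6-(5-methylhex-4-en-2-yl)-2-oxo-2H-pyran-4-yl butanoate (racemic) | CCCC(=O)OC1=CC(=O)OC(C(C)CC=C(C)C)=C1 | intermediate
5 | 3-butanoyl-4-hydroxy-6-(5-methylhex-4-en-2-yl)-2H-pyran-2-one (racemic) | CCCC(=O)C1=C(O)C=C(C(C)CC=C(C)C)OC1=O | intermediate
6 | 4-hydroxy-3-[1-(hydroxyimino)butyl]-6-(5-methylhex-4-en-2-yl)-2H-pyran-2-one (racemic) | CCCC(=NO)C1=C(O)C=C(C(C)CC=C(C)C)OC1=O | intermediate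
7 | 6-(5-methylhex-4-en-2-yl)-3-propyl-4H-pyrano[3,4-d][1,2]oxazol-4-one (racemic) | CCCC1=NOC2=C1C(=O)OC(C(C)CC=C(C)C)=C2 | intermediate
8 | 5-benzyl-2-mesityl-3-{[5-(3,6-dimethyl-2-oxidohepta-1,5-dien-1-yl)-3-propyl-1,2-oxazol-4-yl]carbonyl}-6,7-dihydro-5H-pyrrolo[2,1-c][1,2,4]triazol-2-ium (zwitterion, first-formed enolate tautomer; the catalyst unit, a single enantiomer, is written and drawn without its stereodescriptor) | CCCc1noc(C=C([O-])C(C)CC=C(C)C)c1C(=O)C5=[N+](c3c(C)cc(C)cc3C)N=C2N5C(Cc4ccccc4)CC2 | intermediate
9 | (5R)-5-methyl-5-(3-methylbut-2-en-1-yl)-3-propyl-1,2-benzoxazole-4,6(5H,7H)-dione | CCCC1=NOC2=C1C(=O)[C@](C)(CC=C(C)C)C(=O)C2 | intermediate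
10 | (4R)-2-(1-aminobutylidene)-4-methyl-4-(3-methylbut-2-en-1-yl)cyclohexane-1,3,5-trione | CCCC(N)=C1C(=O)[C@](C)(CC=C(C)C)C(=O)CC1=O | intermediate
11 | (4R)-2-butanoyl-3,5-dihydroxy-4-methyl-4-(3-methylbut-2-en-1-yl)cyclohexa-2,5-dien-1-one | CCCC(=O)C1=C(O)[C@](C)(CC=C(C)C)C(O)=CC1=O | intermediate
12 | benzene-1,3,5-triol (phloroglucinol) | Oc1cc(O)cc(O)c1 | starting material
13 | 1-(2,4,6-trihydroxyphenyl)butan-1-one | CCCC(=O)c1c(O)cc(O)cc1O | intermediate
14 | 1-(2,6-dihydroxy-4-methoxyphenyl)butan-1-one | CCCC(=O)c1c(O)cc(OC)cc1O | intermediate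
15 | 1-{3-[(dimethylamino)methyl]-2,6-dihydroxy-4-methoxyphenyl}butan-1-one | CCCC(=O)c1c(O)cc(OC)c(CN(C)C)c1O | intermediate
16 | 2-butanoyl-3-hydroxy-5-methoxy-6-methylidenecyclohexa-2,4-dien-1-one | CCCC(=O)C1=C(O)C=C(OC)C(=C)C1=O | intermediate
17 | (4R)-2-butanoyl-6-[(3-butanoyl-2,4-dihydroxy-6-methoxyphenyl)methyl]-3,5-dihydroxy-4-methyl-4-(3-methylbut-2-en-1-yl)cyclohexa-2,5-dien-1-one (elaphopilosin A) | CCCC(=O)C1=C(O)[C@](C)(CC=C(C)C)C(O)=C(Cc2c(OC)cc(O)c(C(=O)CCC)c2O)C1=O | target

Total step count: 11. Longest linear sequence: 8 steps (steps 1 to 7, then step 11).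

**Steps most likely to fail**

Step 5 (proposed new method). The two enolate geometries may not be discriminated well enough, which would lower the enantiomeric purity, or the ring-opened species may only return to 7 by O-acylation so that conversion stalls. The fallback sets out from 7 and uses known chemistry. NaOMe in methanol at reflux opens the lactone to the methyl ester and closes the carbocycle by Claisen condensation (the alkoxide-mediated rearrangement of enol lactones to cyclic 1,3-diones), which should give racemic 5-methyl-5-(3-methylbut-2-en-1-yl)-3-propyl-1,2-benzoxazole-4,6(5H,7H)-dione F1. Mo(CO)6 in wet acetonitrile should then give racemic 2-(1-aminobutylidene)-4-methyl-4-(3-methylbut-2-en-1-yl)cyclohexane-1,3,5-trione F2. Amine exchange with (S)-1-phenylethylamine in hot ethanol should give two diastereomeric enaminones, separable by crystallisation or chromatography: (4R)-4-methyl-4-(3-methylbut-2-en-1-yl)-2-(1-{[(1S)-1-phenylethyl]amino}butylidene)cyclohexane-1,3,5-trione F3 and its (4S) diastereomer (4S)-4-methyl-4-(3-methylbut-2-en-1-yl)-2-(1-{[(1S)-1-phenylethyl]amino}butylidene)cyclohexane-1,3,5-trione F4. F3 is hydrolysed with aqueous NaOH as in step 7 and returns to the route at 11.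

Step 11. The quinone methide may be captured a second time at the free aromatic position of the product, may add to a second molecule of 15, or the liberated dimethylamine may condense with the butanoyl carbonyl. The fallback sets out from 11 and 14 with the roles reversed. Compound 11 is aminomethylated at its ring CH with dimethylmethylideneammonium iodide to give (4R)-2-butanoyl-6-[(dimethylamino)methyl]-3,5-dihydroxy-4-methyl-4-(3-methylbut-2-en-1-yl)cyclohexa-2,5-dien-1-one F5. Heating F5 with an excess of 14 and NaOAc in dioxane should expel dimethylamine, and the resulting 2-methylidene triketone is trapped by Friedel–Crafts-type Michael addition of the phloroglucinol ring, arriving at 17.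

Step 7. The vinylogous amide may resist hydrolysis, and forcing base may open the ring by retro-Claisen cleavage. The fallback sets out from 10: nitrosative deamination with NaNO2 in aqueous acetic acid at 0 °C (diazotisation of the primary vinylogous amide, loss of dinitrogen, capture by water) should give 11 directly without a new intermediate.

Further compounds
F1 | step 5 | racemic 5-methyl-5-(3-methylbut-2-en-1-yl)-3-propyl-1,2-benzoxazole-4,6(5H,7H)-dione | CCCC1=NOC2=C1C(=O)C(C)(CC=C(C)C)C(=O)C2
F2 | step 5 | racemic 2-(1-aminobutylidene)-4-methyl-4-(3-methylbut-2-en-1-yl)cyclohexane-1,3,5-trione | CCCC(N)=C1C(=O)C(C)(CC=C(C)C)C(=O)CC1=O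
F3 | step 5 | (4R)-4-methyl-4-(3-methylbut-2-en-1-yl)-2-(1-{[(1S)-1-phenylethyl]amino}butylidene)cyclohexane-1,3,5-trione | CCCC(N[C@@H](C)c1ccccc1)=C1C(=O)[C@](C)(CC=C(C)C)C(=O)CC1=O
F4 | step 5 | (4S)-4-methyl-4-(3-methylbut-2-en-1-yl)-2-(1-{[(1S)-1-phenylethyl]amino}butylidene)cyclohexane-1,3,5-trione | CCCC(N[C@@H](C)c1ccccc1)=C1C(=O)[C@@](C)(CC=C(C)C)C(=O)CC1=O
F5 | step 11 | (4R)-2-butanoyl-6-[(dimethylamino)methyl]-3,5-dihydroxy-4-methyl-4-(3-methylbut-2-en-1-yl)cyclohexa-2,5-dien-1-one | CCCC(=O)C1=C(O)[C@](C)(CC=C(C)C)C(O)=C(CN(C)C)C1=O
F0 | step 7 | none | none
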